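Take the two earlier runs and examine them one question at a time.

| flask | substrate | reagent | remark | time |
|---|---|---|---|---|
| winter | 0.010 M | 0.013 M | run made earlier |  |
| spring | 0.010 M | 0.033 M | run made earlier |  |
| amber | 0.010 M | 0.0150 M |  | 25 min |
| green | 0.010 M | 0.0250 M |  | 25 min |
| ochre | 0.010 M | 0.0400 M |  | 25 min |

| run | time / min | double product / % | first product / % |
|---|---|---|---|
| winter | 1.00 | 2.9 | 22.9 |
| winter | 2.50 | 9.9 | 30.5 |
| winter | 5.00 | 18.9 | 25.9 |
| winter | 8.00 | 27.2 | 18.7 |
| winter | 10.0 | 31.1 | 14.9 |
| winter | 15.0 | 38.5 | 9.5 |
| winter | 20.0 | 43.5 | 6.9 |
| spring | 2.50 | 37.0 | 30.7 |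
| spring | 5.00 | 59.6 | 15.8 |
| spring | 8.00 | 73.4 | 8.5 |
| spring | 10.0 | 79.2 | 5.8 |
| spring | 12.0 | 83.0 | 4.5 |
| spring | 15.0 | 87.6 | 3.2 |
| spring | 20.0 | 91.7 | 1.7 |

(readings scatter by 0.3 percentage points)

* how much double product is there at the end, in percent of the substrate charged: for each flask in turn (amber, green, ochre)



What stands in the flask that nobody read? By-product and reagent, and they can be counted: each first product has released one by-product and each double product two, and every release used one reagent. Whatever is neither first nor double product I call the rest, and I count it as substrate.

Is the step from substrate and reagent to first product and by-product a fast equilibrium? Then one ratio should hold. Winter at 5.00 min has [by-product] 0.00637 M and gives 0.451. Spring at 10.0 min has 0.0164 M and gives 0.383. The two are not equal, so their mean 0.417 is a working value, and I carry it as the balance ratio, [first product][by-product] over [rest][reagent].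

Two readings could be luck, so what can it predict? It gives the share of undoubled material standing as first product: ratio×[reagent] over [by-product] + ratio×[reagent]. Double product forms at k[first product][reagent], and the readings from 5.00 min to 8.00 min in spring give k = 20.5 M⁻¹ min⁻¹. So undoubled material decays at each moment in a pseudo-first-order way, with a momentary constant k × share × [reagent].

Does that survive a test? At 15.0 min spring has [by-product] 0.0178 M, so I reckon 0.0812 min⁻¹, and its last readings decay at 0.0803 min⁻¹.

And ochre? Late in ochre I expect [by-product] near twice the substrate charge, which leaves [reagent] at 0.0200 M and a constant of 0.121 min⁻¹. Ochre has more reagent than spring, so I take spring's undoubled 20.8% at 10.0 min as a high estimate for ochre at that time. Decay over the remaining 15.0 min then gives a low estimate of 96.6% double product in ochre.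

The forecast says the first step looks like “a fast reversible equilibrium that releases a by-product” and gives 54%, 81% and 98.5%, its ochre value standing above my low estimate.

The flasks give 55.1%, 84.7% and 97.3%, with ochre above my low estimate.

    reagent + first product → double product + by-product (k = 12.0 M⁻¹ min⁻¹)
    substrate + reagent ⇌ first product + by-product (K = 0.740, k = 29.0 M⁻¹ min⁻¹)
    reagent + other mono adduct → double product + by-product (k = 34.0 M⁻¹ min⁻¹)
    substrate + reagent → other mono adduct + by-product (k = 6.60 M⁻¹ min⁻¹)
    first product ⇌ isomer of the product (K = 0.450, k = 0.0290 min⁻¹)

Green's rest at 25 min is substrate 8.04%, other mono adduct 1.90% and isomer of the product 2.82%. Applied to amber's first and double product, the ratio 0.417 gives a rest of 37.7%, against 40.1% in amber. In green it gives 13.4%, against 12.8%.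

(The data stem from a simulated flask for substances that don't exist, and the scatter is random.)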